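The cyclohexane ring (C1 quaternary, C2 methylidene-bearing, C3 CHMe, C4–C6 CH2) is cut at C4–C5 and C6–C1: C4–C3–C2–C1 is a latent 2-oxydiene (C2 as enol-ether carbon), C5–C6 an ethylene unit. The key step is a Diels–Alder reaction between a 2-alkoxydiene locked in a dihydrofuran and a chiral acrylimide. It forms both bonds and the quaternary centre C1 in one operation; the acyl group left on C5 is activator, carrier of chirality and conformational anchor, under which C3 equilibrates to the required configuration before the group is excised by decarboxylation. The precursor, 4-methyl-5-isopropenyl-2,3-dihydrofuran, looks unlike the ring: its oxygen ends as the side-chain handle.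

Key step: step 4

Remark: C1–C6 in the text always mean the ring carbons of the target as defined above, whatever the locants inside compound names.
Remark: 3 is drawn as the open hydroxy ketone; it equilibrates with its lactol, which does not affect step 2. Imide 7 is prepared (step 3) rather than assumed to be purchasable.

Step 1
Reactants: 1 3-methyloxolan-2-one (α-methyl-γ-butyrolactone, racemic); 2 isopropenylmagnesium bromide
Product: 3 6-hydroxy-2,4-dimethylhex-1-en-3-one (racemic)
Conditions: 2 (1.1 equiv), THF, −78 to −40 °C; aq. NH4Cl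
Reagents that add atoms: none
Why: Grignard mono-addition to a lactone, in which the magnesium hemiketal formed at low temperature should not collapse to the ketone before the quench, so a second addition is avoided; the α-stereocentre is irrelevant because it becomes sp2 in step 2.

Step 2
Reactants: 3 6-hydroxy-2,4-dimethylhex-1-en-3-one
Product: 4 4-methyl-5-(prop-1-en-2-yl)-2,3-dihydrofuran
Conditions: PPTS (5 mol %), benzene, reflux, Dean–Stark trap; K2CO3, distillation
Reagents that add atoms: none
Why: acid-catalysed cyclodehydration of a γ-hydroxy ketone through its lactol and oxocarbenium ion, which can lose only the ring proton next to the methyl group, should give the conjugated endocyclic enol ether, whose ring holds the oxygen and the ring CH2 cis on the new double bond.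

Step 3
Reactants: 5 (S)-4-benzyloxazolidin-2-one; 6 acryloyl chloride
Product: 7 (S)-3-acryloyl-4-benzyloxazolidin-2-one
Conditions: n-BuLi, THF, −78 °C; then 6, −78 to 0 °C
Reagents that add atoms: none
Why: N-acylation of the lithiated oxazolidinone by an acid chloride, which at low temperature should outrun conjugate addition to the acryloyl group; the stereocentre of 5 is not touched.

Step 4
Reactants: 4 4-methyl-5-(prop-1-en-2-yl)-2,3-dihydrofuran; 7 (S)-3-acryloyl-4-benzyloxazolidin-2-one
Product: 9 (S)-4-benzyl-3-[(1S,3R,5R)-3-(2-hydroxyethyl)-3,5-dimethyl-4-oxocyclohexane-1-carbonyl]oxazolidin-2-one, via bicyclic enol ether cycloadduct 8 (not isolated)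
Conditions: Et2AlCl (1.4 equiv), 4 (2 equiv), CH2Cl2, −78 °C, 1 h; then 1 M HCl, THF, 23 °C, 12 h
Reagents that add atoms: water (SMILES O)
Why: Et2AlCl converts 7 into its cationic, chelated s-cis complex, which should add to the 2-alkoxydiene 4 in a concerted but asynchronous endo Diels–Alder reaction in which the bond from the enol-ether β-carbon (future C1) to the CH2 terminus of the acrylimide (C6) leads and the C4–C5 bond follows; the closest known reaction type is the Lewis-acid-promoted Diels–Alder reaction of N-acryloyl oxazolidinones with oxygenated dienes. The carbocycle closes by suprafacial [4+2] cycloaddition, and the dihydrofuran ring is carried along and opened only by the aqueous acid. C5 is controlled by the auxiliary (attack on the Cα-si face, anti to the benzyl group of the chelate), and C1 by the endo rule combined with the ring-fixed diene geometry, in which the ring CH2 is the outside and the methyl the inside substituent, so that acyl group and future side chain become cis. C3 is set last: acid hydrolysis gives the ketone, whose CHMe centre equilibrates through the enol to the chair with acyl, hydroxyethyl and C3-methyl all equatorial, the epimer requiring a syn-diaxial methyl/methyl pair or two syn-axial chains. The step needs regio-, endo- and π-facial selectivity, secured by the ring oxygen on C2, by the compact chelated transition state and by the benzyl group; isomers from an exo approach are diastereomers of 9 and can be separated.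

Step 5
Reactants: 9 (S)-4-benzyl-3-[(1S,3R,5R)-3-(2-hydroxyethyl)-3,5-dimethyl-4-oxocyclohexane-1-carbonyl]oxazolidin-2-one
Product: 10 (1S,3R,5R)-3-(2-hydroxyethyl)-3,5-dimethyl-4-oxocyclohexane-1-carboxylic acid
Conditions: LiOH, H2O2, THF/H2O, 0 to 23 °C; aq. Na2SO3; HCl to pH 2
Reagents that add atoms: hydrogen peroxide (SMILES OO)
Why: hydroperoxide-mediated cleavage of an N-acyl oxazolidinone at the exocyclic carbonyl, after which the carboxylate α-carbon cannot be deprotonated and the basic medium keeps the CHMe centre next to the ketone at the anchored equilibrium.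

Step 6
Reactants: 10 (1S,3R,5R)-3-(2-hydroxyethyl)-3,5-dimethyl-4-oxocyclohexane-1-carboxylic acid
Product: 11 (2R,6R)-2-(2-hydroxyethyl)-2,6-dimethylcyclohexan-1-one
Conditions: 9-mesityl-10-phenylacridinium tetrafluoroborate (5 mol %), PhSSPh (10 mol %), i-Pr2NEt (20 mol %), CF3CH2OH, blue LEDs, 23 °C
Reagents that add atoms: none
Why: photoredox hydrodecarboxylation (the catalytic counterpart of the Barton decarboxylation), in which the excited acridinium oxidises the carboxylate, CO2 is lost and the secondary ring radical takes hydrogen from thiophenol, so C5 becomes CH2 and the two remaining stereocentres are not touched.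

Step 7
Reactants: 11 (2R,6R)-2-(2-hydroxyethyl)-2,6-dimethylcyclohexan-1-one
Product: 12 2-[(1R,3R)-1,3-dimethyl-2-methylidenecyclohexyl]ethan-1-ol
Conditions: Cp2TiMe2 (3.5 equiv), toluene, 70 °C, dark
Reagents that add atoms: dimethyltitanocene Cp2TiMe2 (SMILES C[Ti](C)(C1C=CC=C1)C1C=CC=C1)
Why: Petasis methylenation, in which the thermally formed titanocene methylidene adds to the hindered carbonyl and the oxatitanacyclobutane collapses to the alkene under non-basic conditions, so the CHMe centre should not epimerise although the anchor is gone; the excess reagent covers the free hydroxyl.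

Step 8
Reactants: 12 2-[(1R,3R)-1,3-dimethyl-2-methylidenecyclohexyl]ethan-1-ol
Product: 13 2-[(1R,3R)-1,3-dimethyl-2-methylidenecyclohexyl]ethyl 4-methylbenzenesulfonate
Conditions: TsCl, pyridine, CH2Cl2, 0 °C
Reagents that add atoms: 4-methylbenzenesulfonyl chloride (SMILES Cc1ccc(cc1)S(Cl)(=O)=O)
Why: sulfonylation of the unhindered primary alcohol, chosen over an iodide made with iodine because the latter could trigger iodoetherification onto the nearby exocyclic alkene.

Step 9
Reactants: 13 2-[(1R,3R)-1,3-dimethyl-2-methylidenecyclohexyl]ethyl 4-methylbenzenesulfonate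
Product: 14 (1R,3R)-1-(but-3-yn-1-yl)-1,3-dimethyl-2-methylidenecyclohexane
Conditions: lithium acetylide–ethylenediamine complex (LiC≡CH·H2NCH2CH2NH2), DMSO, 23 °C
Reagents that add atoms: lithium acetylide (SMILES [Li]C#C)
Why: SN2 alkylation of acetylide at a primary sulfonate that lies two carbons from the quaternary centre and is therefore not neopentyl.

Step 10
Reactants: 15 1,2,4,5-tetramethoxybenzene
Product: 16 (2,3,5,6-tetramethoxyphenyl)methanol
Conditions: n-BuLi, THF, 0 °C; (CH2O)n, 0 to 23 °C; H2O
Reagents that add atoms: paraformaldehyde as formaldehyde (SMILES C=O)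
Why: directed ortho-lithiation between two methoxy groups followed by hydroxymethylation of the aryllithium with formaldehyde.

Step 11
Reactants: 16 (2,3,5,6-tetramethoxyphenyl)methanol
Product: 17 3-(chloromethyl)-1,2,4,5-tetramethoxybenzene
Conditions: SOCl2, pyridine, CH2Cl2, 0 °C; used at once
Reagents that add atoms: thionyl chloride (SMILES ClS(Cl)=O)
Why: chlorodehydroxylation of an electron-rich benzylic alcohol through its chlorosulfite.

Step 12
Reactants: 14 (1R,3R)-1-(but-3-yn-1-yl)-1,3-dimethyl-2-methylidenecyclohexane; 17 3-(chloromethyl)-1,2,4,5-tetramethoxybenzene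
Product: 19 3-[(2E)-5-[(1R,3R)-1,3-dimethyl-2-methylidenecyclohexyl]-3-methylpent-2-en-1-yl]-1,2,4,5-tetramethoxybenzene, via E-alkenyldimethylalane 18 (not isolated)
Conditions: Me3Al (2 equiv), Cp2ZrCl2 (0.25 equiv), CH2Cl2, 0 to 23 °C; volatiles removed; then 17, Pd(PPh3)4 (5 mol %), THF, 23 °C
Reagents that add atoms: trimethylaluminium (SMILES C[Al](C)C)
Why: Negishi zirconium-catalysed carboalumination adds methyl and aluminium syn across the terminal alkyne (methyl to the internal carbon), which fixes the E trisubstituted alkene, and the alkenylalane is then cross-coupled with the benzylic chloride under palladium catalysis with retention of geometry, the 1,1-disubstituted exocyclic alkene being inert to both operations.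

Step 13
Reactants: 19 3-[(2E)-5-[(1R,3R)-1,3-dimethyl-2-methylidenecyclohexyl]-3-methylpent-2-en-1-yl]-1,2,4,5-tetramethoxybenzene
Product: 20 2,5-dimethoxy-3-[(2E)-5-[(1R,3R)-1,3-dimethyl-2-methylidenecyclohexyl]-3-methylpent-2-en-1-yl]cyclohexa-2,5-diene-1,4-dione
Conditions: (NH4)2Ce(NO3)6 (2.5 equiv), MeCN/H2O, 0 °C
Reagents that add atoms: water (SMILES O)
Why: oxidative demethylation of a para-dimethoxyarene to the para-quinone through the arene radical cation and attack of water, in which either para pair of methoxy groups leads to the same 2,5-dimethoxyquinone and the isolated alkenes should survive the short exposure at 0 °C.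

Step 14
Reactants: 20 2,5-dimethoxy-3-[(2E)-5-[(1R,3R)-1,3-dimethyl-2-methylidenecyclohexyl]-3-methylpent-2-en-1-yl]cyclohexa-2,5-diene-1,4-dione
Product: 21 metachromin A, 2-hydroxy-5-methoxy-3-[(2E)-5-[(1R,3R)-1,3-dimethyl-2-methylidenecyclohexyl]-3-methylpent-2-en-1-yl]cyclohexa-2,5-diene-1,4-dione
Conditions: HClO4 (60% aq.), THF, 23 °C
Reagents that add atoms: water (SMILES O)
Why: acid-catalysed addition–elimination at a vinylogous ester, in which the methoxy group wedged between the side chain and a carbonyl is twisted out of conjugation and gives an internally hydrogen-bonded hydroxyquinone on hydrolysis, so it should be exchanged selectively while the methoxy group next to the ring hydrogen stays.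

Compound list
1 | 3-methyloxolan-2-one (α-methyl-γ-butyrolactone, racemic) | CC1CCOC1=O | starting material
2 | isopropenylmagnesium bromide (prop-1-en-2-ylmagnesium bromide) | C=C(C)[Mg]Br | starting material
3 | 6-hydroxy-2,4-dimethylhex-1-en-3-one (racemic) | C=C(C)C(=O)C(C)CCO | intermediate
4 | 4-methyl-5-(prop-1-en-2-yl)-2,3-dihydrofuran | CC1=C(OCC1)C(C)=C | intermediate
5 | (S)-4-benzyloxazolidin-2-one | O=C1N[C@@H](Cc2ccccc2)CO1 | starting material
6 | acryloyl chloride | C=CC(=O)Cl | starting material
7 | (S)-3-acryloyl-4-benzyloxazolidin-2-one | C=CC(=O)N1C(=O)OC[C@@H]1Cc1ccccc1 | intermediate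
8 | (S)-4-benzyl-3-[(3aR,5S)-3a,7-dimethyl-2,3,3a,4,5,6-hexahydro-1-benzofuran-5-carbonyl]oxazolidin-2-one | CC1=C2OCC[C@@]2(C)C[C@@H](C(=O)N3C(=O)OC[C@@H]3Cc3ccccc3)C1 | intermediate (not isolated)
9 | (S)-4-benzyl-3-[(1S,3R,5R)-3-(2-hydroxyethyl)-3,5-dimethyl-4-oxocyclohexane-1-carbonyl]oxazolidin-2-one | O=C1[C@H](C)C[C@H](C(=O)N2C(=O)OC[C@@H]2Cc2ccccc2)C[C@]1(C)CCO | intermediate
10 | (1S,3R,5R)-3-(2-hydroxyethyl)-3,5-dimethyl-4-oxocyclohexane-1-carboxylic acid | O=C1[C@H](C)C[C@H](C(=O)O)C[C@]1(C)CCO | intermediate
11 | (2R,6R)-2-(2-hydroxyethyl)-2,6-dimethylcyclohexan-1-one | O=C1[C@H](C)CCC[C@]1(C)CCO | intermediate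
12 | 2-[(1R,3R)-1,3-dimethyl-2-methylidenecyclohexyl]ethan-1-ol | C=C1[C@H](C)CCC[C@]1(C)CCO | intermediate
13 | 2-[(1R,3R)-1,3-dimethyl-2-methylidenecyclohexyl]ethyl 4-methylbenzenesulfonate | C=C1[C@H](C)CCC[C@]1(C)CCOS(=O)(=O)c1ccc(C)cc1 | intermediate
14 | (1R,3R)-1-(but-3-yn-1-yl)-1,3-dimethyl-2-methylidenecyclohexane | C=C1[C@H](C)CCC[C@]1(C)CCC#C | intermediate
15 | 1,2,4,5-tetramethoxybenzene | COc1cc(OC)c(OC)cc1OC | starting material
16 | (2,3,5,6-tetramethoxyphenyl)methanol | COc1cc(OC)c(OC)c(CO)c1OC | intermediate
17 | 3-(chloromethyl)-1,2,4,5-tetramethoxybenzene | COc1cc(OC)c(OC)c(CCl)c1OC | intermediate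
18 | dimethyl[(1E)-4-[(1R,3R)-1,3-dimethyl-2-methylidenecyclohexyl]-2-methylbut-1-en-1-yl]alumane | C=C1[C@H](C)CCC[C@]1(C)CC/C(C)=C/[Al](C)C | intermediate (not isolated)
19 | 3-[(2E)-5-[(1R,3R)-1,3-dimethyl-2-methylidenecyclohexyl]-3-methylpent-2-en-1-yl]-1,2,4,5-tetramethoxybenzene | C=C1[C@H](C)CCC[C@]1(C)CC/C(C)=C/Cc1c(OC)c(OC)cc(OC)c1OC | intermediate
20 | 2,5-dimethoxy-3-[(2E)-5-[(1R,3R)-1,3-dimethyl-2-methylidenecyclohexyl]-3-methylpent-2-en-1-yl]cyclohexa-2,5-diene-1,4-dione | C=C1[C@H](C)CCC[C@]1(C)CC/C(C)=C/CC1=C(OC)C(=O)C=C(OC)C1=O | intermediate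
21 | metachromin A | C=C1[C@H](C)CCC[C@]1(C)CC/C(C)=C/CC1=C(O)C(=O)C=C(OC)C1=O | target

Total step count: 14. Longest linear sequence: 11 steps (1, 2, 4, 5, 6, 7, 8, 9, 12, 13, 14).

Steps most likely to fail

Step 4. The electron-rich, acid-labile diene may oligomerise under the stoichiometric aluminium Lewis acid. A stepwise, zwitterionic addition could also loosen the endo link between C5 and C1, which would lower the enantiomeric purity once C5 is excised. The fallback replaces auxiliary control by catalyst control with a much weaker Lewis acid. It sets out from 4, which is combined with commercial 3-acryloyloxazolidin-2-one and 10 mol % of the divalent-copper complex of Cu(SbF6)2 with (R,R)-2,2'-(propane-2,2-diyl)bis(4-tert-butyl-4,5-dihydrooxazole) in CH2Cl2 at −20 °C. The square-planar chelate of this ligand exposes the same Cα-si face, so the reaction should give 3-[(3aR,5S)-3a,7-dimethyl-2,3,3a,4,5,6-hexahydro-1-benzofuran-5-carbonyl]oxazolidin-2-one F1. Hydrolysis and equilibration with 1 M HCl in THF should give 3-[(1S,3R,5R)-3-(2-hydroxyethyl)-3,5-dimethyl-4-oxocyclohexane-1-carbonyl]oxazolidin-2-one F2, and LiOH/H2O2 then returns to the route at 10.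

Step 7. Olefination of the doubly flanked carbonyl may be slow and compete with enolisation, which at this stage would scramble C3 because the anchoring group has already been removed. The fallback moves the olefination in front of the decarboxylation, so that the anchor is still in place. It sets out from 10: Wittig methylenation with excess Ph3P=CH2 (Ph3PCH3Br, KOt-Bu, toluene, 90 °C) should give (1S,3R,5R)-3-(2-hydroxyethyl)-3,5-dimethyl-4-methylidenecyclohexane-1-carboxylic acid F3, any enolisation before olefination returning to the all-equatorial isomer. Barton decarboxylation through 2-thioxopyridin-1(2H)-yl (1S,3R,5R)-3-(2-hydroxyethyl)-3,5-dimethyl-4-methylidenecyclohexane-1-carboxylate F4 (N-hydroxypyridine-2-thione, DCC; then Bu3SnH, hν) comes back to the route at 12.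

Step 14. Hydrolysis may occur at the wrong vinylogous ester, or the acid may induce cyclisation of the new hydroxyl onto the trisubstituted alkene and migration of the exocyclic double bond. The fallback is exhaustive hydrolysis followed by selective re-methylation. It sets out from 20: aqueous NaOH in MeOH/THF should hydrolyse both methoxy groups to 2,5-dihydroxy-3-[(2E)-5-[(1R,3R)-1,3-dimethyl-2-methylidenecyclohexyl]-3-methylpent-2-en-1-yl]cyclohexa-2,5-diene-1,4-dione F5. Acid-catalysed vinylogous esterification (MeOH, BF3·OEt2, 0 °C) is then expected to methylate only the hydroxyl next to the ring hydrogen, the one beside the side chain being shielded, and so comes back to the route at 21.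

Further compounds
F1 | step 4 | 3-[(3aR,5S)-3a,7-dimethyl-2,3,3a,4,5,6-hexahydro-1-benzofuran-5-carbonyl]oxazolidin-2-one | CC1=C2OCC[C@@]2(C)C[C@@H](C(=O)N3CCOC3=O)C1
F2 | step 4 | 3-[(1S,3R,5R)-3-(2-hydroxyethyl)-3,5-dimethyl-4-oxocyclohexane-1-carbonyl]oxazolidin-2-one | O=C1[C@H](C)C[C@H](C(=O)N2CCOC2=O)C[C@]1(C)CCO
F3 | step 7 | (1S,3R,5R)-3-(2-hydroxyethyl)-3,5-dimethyl-4-methylidenecyclohexane-1-carboxylic acid | C=C1[C@H](C)C[C@H](C(=O)O)C[C@]1(C)CCO
F4 | step 7 | 2-thioxopyridin-1(2H)-yl (1S,3R,5R)-3-(2-hydroxyethyl)-3,5-dimethyl-4-methylidenecyclohexane-1-carboxylate | C=C1[C@H](C)C[C@H](C(=O)On2ccccc2=S)C[C@]1(C)CCO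
F5 | step 14 | 2,5-dihydroxy-3-[(2E)-5-[(1R,3R)-1,3-dimethyl-2-methylidenecyclohexyl]-3-methylpent-2-en-1-yl]cyclohexa-2,5-diene-1,4-dione | C=C1[C@H](C)CCC[C@]1(C)CC/C(C)=C/CC1=C(O)C(=O)C=C(O)C1=O
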